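Ring C of unit 1 (O1, C2, C3, C4, C4a, C8a), taken without ring A, is a 2,3-dihydropyran-4-one whose cis C2 (catechol ring B) and C3 (ring D, attached through C8'') centres are those of an endo aldehyde–diene cycloadduct. The route rests on disconnecting C2–C3 and O1–C8a: one hetero-Diels–Alder reaction under a chiral chromium salen complex closes ring C and sets both centres as (2R,3R). Its precursor is a (1E,3Z)-1-methoxy-3-silyloxybutadiene whose terminus carries the complete benzyl-protected (R)-flavanone unit 2 (rings D, F, E); the partner is 3,4-bis(benzyloxy)benzaldehyde. Ring A is then annulated onto C4a=C8a and aromatised, and hydrogenolysis finishes.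

Key step: step 11

Remark: the target is the 2,3-cis isomer, (2R,3R) in unit 1 and (2R) at C2'' of unit 2; unit 1 atoms are unprimed, unit 2 atoms double-primed.
Remark: ArD = (2R)-5,7-bis(benzyloxy)-2-[4-(benzyloxy)phenyl]-4-oxochroman-8-yl; ArB = 3,4-bis(benzyloxy)phenyl; salen = N,N'-bis(3,5-di-tert-butylsalicylidene)cyclohexane-1,2-diaminate; Ph-bod = 2,5-diphenylbicyclo[2.2.2]octa-2,5-diene.
Assumption: the sense of induction of the two chiral catalysts (steps 5 and 11) is assigned by analogy with simple substrates; the other antipode of each ligand is equally available if a model run shows the opposite sense.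

Step 1
Reactants: 1 2,4,6-trihydroxyacetophenone
Product: 2 1-[2,4-bis(benzyloxy)-6-hydroxyphenyl]ethanone
Conditions: BnBr (2.1 equiv), K2CO3, DMF, rt
Reagents that add atoms: benzyl bromide, BrCc1ccccc1
Why: Williamson etherification that should stop at the dibenzyl ether, because the last ortho hydroxyl is hydrogen-bonded to the acetyl group and alkylates much more slowly.

Step 2
Reactants: 2 1-[2,4-bis(benzyloxy)-6-hydroxyphenyl]ethanone
Product: 3 1-[2-(allyloxy)-4,6-bis(benzyloxy)phenyl]ethanone
Conditions: allyl bromide, K2CO3, DMF, 60 °C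
Reagents that add atoms: allyl bromide, BrCC=C
Why: Williamson etherification under forcing conditions, which should overcome the chelation of the remaining phenol.

Step 3
Reactants: 3 1-[2-(allyloxy)-4,6-bis(benzyloxy)phenyl]ethanone
Product: 4 1-[3-allyl-4,6-bis(benzyloxy)-2-hydroxyphenyl]ethanone
Conditions: N,N-diethylaniline, 200 °C
Reagents that add atoms: none
Why: Aromatic Claisen rearrangement, a [3,3] shift that can only deliver the allyl group to the one free ortho carbon, the later C8''.

Step 4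
Reactants: 4 1-[3-allyl-4,6-bis(benzyloxy)-2-hydroxyphenyl]ethanone
Product: 6 8-allyl-5,7-bis(benzyloxy)-4H-chromen-4-one, via enaminone 5 (not isolated)
Conditions: Me2NCH(OMe)2, toluene, 100 °C; then AcOH, 60 °C
Reagents that add atoms: N,N-dimethylformamide dimethyl acetal, COC(OC)N(C)C
Why: Standard chromone synthesis: condensation of the methyl ketone to the enaminone, then acid-mediated addition–elimination of the ortho phenol with loss of dimethylamine.

Step 5
Reactants: 6 8-allyl-5,7-bis(benzyloxy)-4H-chromen-4-one; 7 [4-(benzyloxy)phenyl]boronic acid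
Product: 8 (2R)-8-allyl-5,7-bis(benzyloxy)-2-[4-(benzyloxy)phenyl]chroman-4-one
Conditions: [Rh(OH)((R,R)-Ph-bod)]2 (3 mol% Rh), dioxane/H2O 10:1, 40 °C
Reagents that add atoms: none
Why: Hayashi–Miyaura asymmetric 1,4-addition of an aryl group from monovalent rhodium to the chromone, in which the chiral diene ligand selects the enantioface of C2''=C3'' and so sets C2'' as R; no base is added, so the flavanone should not ring-open.

Step 6
Reactants: 8 (2R)-8-allyl-5,7-bis(benzyloxy)-2-[4-(benzyloxy)phenyl]chroman-4-one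
Product: 9 2-ArD-acetaldehyde
Conditions: OsO4 (2 mol%), NaIO4, 2,6-lutidine, dioxane/H2O 3:1, rt
Reagents that add atoms: sodium periodate (delivers the carbonyl oxygen through OsO4), [Na+].[O-]I(=O)(=O)=O
Why: Lemieux–Johnson oxidative cleavage, which should touch only the terminal alkene under buffered, near-neutral conditions.

Step 7
Reactants: 9 2-ArD-acetaldehyde
Product: 10 1-ArD-but-3-yn-2-ol (both carbinol epimers)
Conditions: HC≡CMgBr (1.3 equiv), THF, −78 °C; NH4Cl (aq)
Reagents that add atoms: ethynylmagnesium bromide, C#C[Mg]Br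
Why: Grignard addition to the aliphatic aldehyde, which at −78 °C should be far more electrophilic than the hindered, donor-substituted aryl ketone of ring F; the new carbinol centre is erased in step 8.

Step 8
Reactants: 10 1-ArD-but-3-yn-2-ol
Product: 11 1-ArD-but-3-yn-2-one
Conditions: Dess–Martin periodinane, CH2Cl2, 0 °C to rt
Reagents that add atoms: none
Why: Dess–Martin oxidation of the propargylic alcohol under neutral conditions, which should spare the benzyl ethers and C2''.

Step 9
Reactants: 11 1-ArD-but-3-yn-2-one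
Product: 12 (E)-1-ArD-4-methoxybut-3-en-2-one
Conditions: MeOH (5 equiv), DABCO (10 mol%), CH2Cl2, 0 °C to rt
Reagents that add atoms: methanol, CO
Why: Amine-catalysed oxa-Michael addition of methanol to the terminal ynone, which should give the thermodynamically preferred E vinylogous ester.

Step 10
Reactants: 12 (E)-1-ArD-4-methoxybut-3-en-2-one
Product: 13 (1Z,3E)-1-ArD-4-methoxy-2-(trimethylsilyloxy)buta-1,3-diene [the (1E,3Z)-1-methoxy-3-silyloxy-4-ArD diene]
Conditions: Me3SiOTf (1.15 equiv), Et3N (2 equiv), Et2O, −78 to 0 °C; filtered, used crude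
Reagents that add atoms: trimethylsilyl trifluoromethanesulfonate, C[Si](C)(C)OS(=O)(=O)C(F)(F)F
Why: Soft enolisation at the benzylic CH2 of the vinylogous ester, the most acidic site, which should give the Z enol silane (ring D syn to OSi, hence outside the diene); a limited amount of silyl triflate at low temperature keeps the ring F ketone largely free, and any enol silane formed there is inert and reverts in the acid treatment of step 11.

Step 11
Reactants: 13 (1Z,3E)-1-ArD-4-methoxy-2-(trimethylsilyloxy)buta-1,3-diene; 14 3,4-bis(benzyloxy)benzaldehyde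
Product: 16 (2R,3R)-2-ArB-3-ArD-2,3-dihydro-4H-pyran-4-one, via silyl enol ether cycloadduct 15 (not isolated)
Conditions: (R,R)-(salen)CrBF4 (10 mol%), 4 Å molecular sieves, t-BuOMe, −20 °C to rt; then CF3CO2H (cat.), CH2Cl2, 0 °C
Reagents that add atoms: none
Why: The cationic trivalent chromium centre binds the aldehyde oxygen anti to the aryl group, and the electron-rich diene adds in a concerted, asynchronous [4+2] cycloaddition in which its ring D-bearing terminus forms C2–C3 and the aldehyde oxygen forms O1–C8a; CF3CO2H then cleaves the enol silane and expels methanol from the C8a acetal to give the enone. The closest known reaction type is the Lewis-acid-catalysed enantioselective hetero-Diels–Alder reaction of 4-substituted 1-alkoxy-3-silyloxy dienes with aromatic aldehydes, which gives cis-2,3-disubstituted dihydropyranones. Ring C closes by an intermolecular suprafacial [4π+2π] cycloaddition, so both bonds form on one face of each partner and no separate cyclisation is needed. C2 is set by the chiral ligand, which exposes the Re face of the bound aldehyde, and C3 follows from the endo transition state together with the Z enol silane that holds ring D on the outside of the diene, which places the two aryl groups cis. The step needs endo over exo and Re over Si selectivity: the fixed diene geometry and a weakly ionising Lewis acid (no stepwise aldol path) secure the first, and catalyst control secures the second because the C2'' centre is remote. The ketone of unit 2 is not a competent heterodienophile, so only the aldehyde reacts.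

Step 12
Reactants: 16 (2R,3R)-2-ArB-3-ArD-2,3-dihydro-4H-pyran-4-one
Product: 17 (2R,3R)-2-ArB-3-ArD-5-(phenylthio)-2,3-dihydro-4H-pyran-4-one
Conditions: PhSCl (1.05 equiv), CH2Cl2, −78 °C; then 2,6-lutidine, −78 to 0 °C
Reagents that add atoms: benzenesulfenyl chloride, ClSc1ccccc1
Why: Electrophilic α-sulfenylation of a vinylogous ester by addition–elimination: the sulfur electrophile adds to the nucleophilic C4a, and the weak base then removes the C4a proton to restore the enone without touching C3 or C2.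

Step 13
Reactants: 17 (2R,3R)-2-ArB-3-ArD-5-(phenylthio)-2,3-dihydro-4H-pyran-4-one
Product: 18 (2R,3R)-2-ArB-3-ArD-5-(phenylsulfinyl)-2,3-dihydro-4H-pyran-4-one (both sulfur epimers)
Conditions: mCPBA (1.0 equiv), CH2Cl2, −78 °C
Reagents that add atoms: 3-chloroperoxybenzoic acid, OOC(=O)c1cccc(Cl)c1
Why: Sulfide-to-sulfoxide oxidation with one equivalent of peracid at low temperature, which should be much faster than any attack on the enone or the arenes; the sulfur configuration is irrelevant because the group is lost in step 16.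

Step 14
Reactants: 19 methyl acetoacetate
Product: 20 methyl 3-(trimethylsilyloxy)but-2-enoate (E/Z mixture)
Conditions: Me3SiCl, Et3N, hexane, rt
Reagents that add atoms: chlorotrimethylsilane, C[Si](C)(C)Cl
Why: O-silylation of the enol of a β-keto ester, a routine enol silane formation.

Step 15
Reactants: 20 methyl 3-(trimethylsilyloxy)but-2-enoate
Product: 21 1-methoxy-1,3-bis(trimethylsilyloxy)buta-1,3-diene (geometry at C1=C2 immaterial)
Conditions: LiN(iPr)2, THF, −78 °C; then Me3SiCl
Reagents that add atoms: chlorotrimethylsilane, C[Si](C)(C)Cl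
Why: γ-Deprotonation of the silyl enol ether ester by the lithium amide and O-silylation of the dienolate, the standard preparation of the bis-silyl dienol ether of an acetoacetate.

Step 16
Reactants: 18 (2R,3R)-2-ArB-3-ArD-5-(phenylsulfinyl)-2,3-dihydro-4H-pyran-4-one; 21 1-methoxy-1,3-bis(trimethylsilyloxy)buta-1,3-diene
Product: 25 (2R,3R)-2-ArB-3-ArD-5,7-dihydroxychroman-4-one, via sulfinyl cycloadduct 22 (not isolated), via dienyl ketal 23 (not isolated), via bis(trimethylsilyl) ether 24 (not isolated)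
Conditions: 21 (4 equiv), toluene, rt to 70 °C; then 1 M HCl, THF, 0 °C
Reagents that add atoms: none
Why: Proposed new method: the sulfinyl group lowers the LUMO of C4a=C8a, so the ketene-acetal diene should add in a polarised [4+2] step with its CH2 terminus at the β-carbon C8a and its acetal carbon at C4a; the cis C8a–H then allows thermal syn elimination of benzenesulfenic acid (a sulfoxide is chosen over a halide because this only β-hydrogen is not acidic and a base would endanger C3), vinylogous loss of methanol aromatises ring A and dilute acid cleaves the two aryl silyl ethers; either face of the dienophile gives the same product since C4a and C8a end sp2; the closest known reaction types are the Diels–Alder/aromatisation of 1,1,3-trioxygenated dienes with halo- or sulfinyl-quinones and the use of vinyl sulfoxides as alkyne equivalents in Diels–Alder reactions.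

Step 17
Reactants: 25 (2R,3R)-2-ArB-3-ArD-5,7-dihydroxychroman-4-one
Product: 26 (2R,3R)-2-(3,4-dihydroxyphenyl)-5,7-dihydroxy-3-[(2R)-5,7-dihydroxy-2-(4-hydroxyphenyl)-4-oxochroman-8-yl]chroman-4-one
Conditions: H2 (1 atm), 10% Pd/C, EtOAc/MeOH 1:1, rt
Reagents that add atoms: none
Why: Hydrogenolysis of the five benzyl ethers under neutral conditions, which should leave both flavanone ketones and the base-sensitive C3, C2 and C2'' centres untouched, provided sulfur by-products were removed by chromatography beforehand.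

Compound list
1 | 2,4,6-trihydroxyacetophenone | CC(=O)c1c(O)cc(O)cc1O | starting material
2 | 1-[2,4-bis(benzyloxy)-6-hydroxyphenyl]ethanone | CC(=O)c1c(O)cc(OCc2ccccc2)cc1OCc1ccccc1 | intermediate
3 | 1-[2-(allyloxy)-4,6-bis(benzyloxy)phenyl]ethanone | CC(=O)c1c(OCC=C)cc(OCc2ccccc2)cc1OCc1ccccc1 | intermediate
4 | 1-[3-allyl-4,6-bis(benzyloxy)-2-hydroxyphenyl]ethanone | CC(=O)c1c(O)c(CC=C)c(OCc2ccccc2)cc1OCc1ccccc1 | intermediate
5 | (E)-1-[3-allyl-4,6-bis(benzyloxy)-2-hydroxyphenyl]-3-(dimethylamino)prop-2-en-1-one | CN(C)/C=C/C(=O)c1c(O)c(CC=C)c(OCc2ccccc2)cc1OCc1ccccc1 | intermediate (not isolated)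
6 | 8-allyl-5,7-bis(benzyloxy)-4H-chromen-4-one | O=c1ccoc2c(CC=C)c(OCc3ccccc3)cc(OCc3ccccc3)c12 | intermediate
7 | [4-(benzyloxy)phenyl]boronic acid | OB(O)c1ccc(OCc2ccccc2)cc1 | starting material
8 | (2R)-8-allyl-5,7-bis(benzyloxy)-2-[4-(benzyloxy)phenyl]chroman-4-one | O=C1C[C@H](c2ccc(OCc3ccccc3)cc2)Oc2c1c(OCc3ccccc3)cc(OCc3ccccc3)c2CC=C | intermediate
9 | 2-[(2R)-5,7-bis(benzyloxy)-2-[4-(benzyloxy)phenyl]-4-oxochroman-8-yl]acetaldehyde | O=C1C[C@H](c2ccc(OCc3ccccc3)cc2)Oc2c1c(OCc3ccccc3)cc(OCc3ccccc3)c2CC=O | intermediate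
10 | (2R)-5,7-bis(benzyloxy)-2-[4-(benzyloxy)phenyl]-8-(2-hydroxybut-3-yn-1-yl)chroman-4-one, both carbinol epimers | O=C1C[C@H](c2ccc(OCc3ccccc3)cc2)Oc2c1c(OCc3ccccc3)cc(OCc3ccccc3)c2CC(O)C#C | intermediate
11 | (2R)-5,7-bis(benzyloxy)-2-[4-(benzyloxy)phenyl]-8-(2-oxobut-3-yn-1-yl)chroman-4-one | O=C1C[C@H](c2ccc(OCc3ccccc3)cc2)Oc2c1c(OCc3ccccc3)cc(OCc3ccccc3)c2CC(=O)C#C | intermediate
12 | (2R)-5,7-bis(benzyloxy)-2-[4-(benzyloxy)phenyl]-8-[(E)-4-methoxy-2-oxobut-3-en-1-yl]chroman-4-one | O=C1C[C@H](c2ccc(OCc3ccccc3)cc2)Oc2c1c(OCc3ccccc3)cc(OCc3ccccc3)c2CC(=O)/C=C/OC | intermediate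
13 | (2R)-5,7-bis(benzyloxy)-2-[4-(benzyloxy)phenyl]-8-[(1Z,3E)-4-methoxy-2-(trimethylsilyloxy)buta-1,3-dien-1-yl]chroman-4-one | O=C1C[C@H](c2ccc(OCc3ccccc3)cc2)Oc2c1c(OCc3ccccc3)cc(OCc3ccccc3)c2/C=C(/C=C/OC)O[Si](C)(C)C | intermediate (key-step precursor)
14 | 3,4-bis(benzyloxy)benzaldehyde | O=Cc1ccc(OCc2ccccc2)c(OCc2ccccc2)c1 | starting material
15 | (2R,3R,6S)-2-ArB-3-ArD-6-methoxy-4-(trimethylsilyloxy)-3,6-dihydro-2H-pyran, all-cis | O=C1C[C@H](c2ccc(OCc3ccccc3)cc2)Oc2c1c(OCc3ccccc3)cc(OCc3ccccc3)c2[C@H]1C(O[Si](C)(C)C)=C[C@@H](OC)O[C@H]1c1ccc(OCc3ccccc3)c(OCc3ccccc3)c1 | intermediate (not isolated)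
16 | (2R,3R)-2-[3,4-bis(benzyloxy)phenyl]-3-[(2R)-5,7-bis(benzyloxy)-2-[4-(benzyloxy)phenyl]-4-oxochroman-8-yl]-2,3-dihydro-4H-pyran-4-one | O=C1C[C@H](c2ccc(OCc3ccccc3)cc2)Oc2c1c(OCc3ccccc3)cc(OCc3ccccc3)c2[C@H]1C(=O)C=CO[C@H]1c1ccc(OCc3ccccc3)c(OCc3ccccc3)c1 | intermediate (key-step product)
17 | 5-(phenylthio) derivative of 16, (2R,3R) | O=C1C[C@H](c2ccc(OCc3ccccc3)cc2)Oc2c1c(OCc3ccccc3)cc(OCc3ccccc3)c2[C@H]1C(=O)C(Sc3ccccc3)=CO[C@H]1c1ccc(OCc3ccccc3)c(OCc3ccccc3)c1 | intermediate
18 | 5-(phenylsulfinyl) derivative of 16, (2R,3R), both sulfur epimers | O=C1C[C@H](c2ccc(OCc3ccccc3)cc2)Oc2c1c(OCc3ccccc3)cc(OCc3ccccc3)c2[C@H]1C(=O)C(S(=O)c3ccccc3)=CO[C@H]1c1ccc(OCc3ccccc3)c(OCc3ccccc3)c1 | intermediate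
19 | methyl acetoacetate | COC(=O)CC(C)=O | starting material
20 | methyl 3-(trimethylsilyloxy)but-2-enoate, E/Z mixture | COC(=O)C=C(C)O[Si](C)(C)C | intermediate
21 | 1-methoxy-1,3-bis(trimethylsilyloxy)buta-1,3-diene | C=C(O[Si](C)(C)C)C=C(OC)O[Si](C)(C)C | intermediate
22 | (2R,3R)-2-ArB-3-ArD-5-methoxy-4a-(phenylsulfinyl)-5,7-bis(trimethylsilyloxy)-4a,5,8,8a-tetrahydrochroman-4-one; C4a–S cis to C8a–H; mixture at C4a, C5, C8a and sulfur | O=C1C[C@H](c2ccc(OCc3ccccc3)cc2)Oc2c1c(OCc3ccccc3)cc(OCc3ccccc3)c2[C@H]1C(=O)C2(S(=O)c3ccccc3)C(OC)(O[Si](C)(C)C)C=C(O[Si](C)(C)C)CC2O[C@H]1c1ccc(OCc3ccccc3)c(OCc3ccccc3)c1 | intermediate (not isolated)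
23 | (2R,3R)-2-ArB-3-ArD-5-methoxy-5,7-bis(trimethylsilyloxy)-5,8-dihydrochroman-4-one; C4a=C8a restored; mixture at C5 | O=C1C[C@H](c2ccc(OCc3ccccc3)cc2)Oc2c1c(OCc3ccccc3)cc(OCc3ccccc3)c2[C@H]1C(=O)C2=C(CC(O[Si](C)(C)C)=CC2(OC)O[Si](C)(C)C)O[C@H]1c1ccc(OCc3ccccc3)c(OCc3ccccc3)c1 | intermediate (not isolated)
24 | 5,7-bis(trimethylsilyl) ether of 25 | O=C1C[C@H](c2ccc(OCc3ccccc3)cc2)Oc2c1c(OCc3ccccc3)cc(OCc3ccccc3)c2[C@H]1C(=O)c2c(O[Si](C)(C)C)cc(O[Si](C)(C)C)cc2O[C@H]1c1ccc(OCc3ccccc3)c(OCc3ccccc3)c1 | intermediate (not isolated)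
25 | (2R,3R)-2-[3,4-bis(benzyloxy)phenyl]-3-[(2R)-5,7-bis(benzyloxy)-2-[4-(benzyloxy)phenyl]-4-oxochroman-8-yl]-5,7-dihydroxychroman-4-one | O=C1C[C@H](c2ccc(OCc3ccccc3)cc2)Oc2c1c(OCc3ccccc3)cc(OCc3ccccc3)c2[C@H]1C(=O)c2c(O)cc(O)cc2O[C@H]1c1ccc(OCc3ccccc3)c(OCc3ccccc3)c1 | intermediate
26 | (2R,3R)-2-(3,4-dihydroxyphenyl)-5,7-dihydroxy-3-[(2R)-5,7-dihydroxy-2-(4-hydroxyphenyl)-4-oxochroman-8-yl]chroman-4-one | O=C1C[C@H](c2ccc(O)cc2)Oc2c1c(O)cc(O)c2[C@H]1C(=O)c2c(O)cc(O)cc2O[C@H]1c1ccc(O)c(O)c1 | target

Total steps: 17. Longest linear sequence: 15 (steps 1 to 13, then 16 and 17); steps 14 and 15 form the side branch to diene 21.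

Steps most likely to fail

1. Step 16 (ring A annulation). The ketene acetal may only transfer silicon to the sulfoxide oxygen, or it may add once at C8a without closing the second bond, so that no six-membered ring forms; the sulfoxide may also be lost before ring closure. The fallback uses known chemistry and builds ring A before ring C, starting from aldehyde 9. Pinnick oxidation (NaClO2, NaH2PO4, 2-methyl-2-butene) would give [(2R)-5,7-bis(benzyloxy)-2-[4-(benzyloxy)phenyl]-4-oxochroman-8-yl]acetic acid F1. Friedel–Crafts acylation of phloroglucinol with F1 (BF3·OEt2, 50 to 60 °C) would give the deoxybenzoin (2R)-5,7-bis(benzyloxy)-2-[4-(benzyloxy)phenyl]-8-[2-oxo-2-(2,4,6-trihydroxyphenyl)ethyl]chroman-4-one F2. Amine-mediated condensation of F2 with aldehyde 14 (piperidine, EtOH; Knoevenagel condensation, then oxa-Michael closure by an ortho phenol) gives the 2,3-diaryl-5,7-dihydroxychroman-4-one and returns to the route at 25. This classical assembly secures the skeleton but not the stereochemistry: C2 and C3 are not controlled and the trans isomers are expected to predominate. Compound 25 would then have to be separated from three diastereomers, which is possible in principle because the fixed C2'' centre makes all four diastereomeric.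

2. Step 11 (key step). The di-ortho-substituted ring D on the diene terminus may make the cycloaddition slow or shift it towards the exo mode; the enol silane may hydrolyse before it reacts; a stepwise aldol pathway may erode the cis selectivity. The fallback is a stepwise aldol–cyclisation that sets out from enone 12. Its Z boron enolate (diisopinocampheylboron triflate of the appropriate antipode, iPr2NEt, CH2Cl2, −78 °C) should add to aldehyde 14 through a chair transition state to give the syn aldol adduct (2R)-5,7-bis(benzyloxy)-2-[4-(benzyloxy)phenyl]-8-[(1R,2R,4E)-1-[3,4-bis(benzyloxy)phenyl]-1-hydroxy-5-methoxy-3-oxopent-4-en-2-yl]chroman-4-one F3. Mild acid (pyridinium p-toluenesulfonate or CF3CO2H) should then close ring C by oxa-Michael addition and loss of methanol with both centres retained, returning to the route at 16.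

3. Step 12 (sulfenylation at C4a). The sulfur electrophile may attack the very electron-rich ring D at C6'' (or ring B) in competition with the vinylogous ester. The fallback introduces sulfur before the enone exists and sets out from 13 and 14. The cycloaddition of step 11 is run without the acid treatment, and the crude enol silane 15 is treated at −78 °C with PhSCl, which reacts with an enol silane far faster than with an arene. This should give (2R,3R,6S)-2-ArB-3-ArD-6-methoxy-5-(phenylthio)tetrahydro-4H-pyran-4-one F4 (mixture at C5). CF3CO2H then expels methanol and the sequence returns to the route at 17.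

Further compounds
F1 | step 16 | [(2R)-5,7-bis(benzyloxy)-2-[4-(benzyloxy)phenyl]-4-oxochroman-8-yl]acetic acid | O=C1C[C@H](c2ccc(OCc3ccccc3)cc2)Oc2c1c(OCc3ccccc3)cc(OCc3ccccc3)c2CC(=O)O
F2 | step 16 | (2R)-5,7-bis(benzyloxy)-2-[4-(benzyloxy)phenyl]-8-[2-oxo-2-(2,4,6-trihydroxyphenyl)ethyl]chroman-4-one | O=C1C[C@H](c2ccc(OCc3ccccc3)cc2)Oc2c1c(OCc3ccccc3)cc(OCc3ccccc3)c2CC(=O)c1c(O)cc(O)cc1O
F3 | step 11 | (2R)-5,7-bis(benzyloxy)-2-[4-(benzyloxy)phenyl]-8-[(1R,2R,4E)-1-[3,4-bis(benzyloxy)phenyl]-1-hydroxy-5-methoxy-3-oxopent-4-en-2-yl]chroman-4-one | O=C1C[C@H](c2ccc(OCc3ccccc3)cc2)Oc2c1c(OCc3ccccc3)cc(OCc3ccccc3)c2[C@@H](C(=O)/C=C/OC)[C@@H](O)c1ccc(OCc3ccccc3)c(OCc3ccccc3)c1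
F4 | step 12 | (2R,3R,6S)-2-ArB-3-ArD-6-methoxy-5-(phenylthio)tetrahydro-4H-pyran-4-one, mixture at C5 | O=C1C[C@H](c2ccc(OCc3ccccc3)cc2)Oc2c1c(OCc3ccccc3)cc(OCc3ccccc3)c2[C@H]1C(=O)C(Sc3ccccc3)[C@@H](OC)O[C@H]1c1ccc(OCc3ccccc3)c(OCc3ccccc3)c1
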